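**Assumption:** positions are given in gibberellane numbering (C-1 to C-19; α is the face of the lactone oxygen, β the face of H-5 and H-9) for every intermediate.

## Retrosynthetic overview

1. Target ← hydrolysis of its 7,18-dimethyl ester; ring D ← SmI2 ketyl–alkyne closure (C-13 to C-16) of an 8β-propargyl C-13 ketone.
2. Quaternary C-8 ← conjugate propargylation of a ring B/ring C enone; ring B ← intramolecular Stork–Danheiser addition of the C-6 ester enolate to the C-8 carbonyl.
3. Late fragment union (C-9 to C-10): Reformatsky-type aldol of a ring C bromo vinylogous ester with an enantioenriched ring A keto triester; the new alkoxide closes the 19,10-lactone in the same operation.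
4. Ring A fragment ← asymmetric intramolecular malonate Michael addition (sets C-5), from malonic acid, 5-bromopent-1-ene and propiolic acid; ring C fragment ← cyclohexane-1,3-dione; C-15 to C-17 ← propargyl bromide.
5. Order of ring formation: ring A, lactone (ring C already attached), ring B, ring D.

## Route

Step 1
Reactants: 1 malonic acid
Product: 2 dimethyl malonate
Conditions: MeOH, H2SO4 (cat.), reflux
Reagents that add atoms: methanol, CO
Why: Fischer esterification in excess methanol converts both carboxyl groups to methyl esters and creates no stereocentre.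

Step 2
Reactants: 2 dimethyl malonate; 3 5-bromopent-1-ene
Product: 4 dimethyl 2-(pent-4-en-1-yl)malonate
Conditions: NaH, THF–DMF, 0 to 60 °C
Reagents that add atoms: none
Why: Malonic ester alkylation (displacement of the primary bromide by the sodium enolate) attaches C-1 to C-3 and the future C-10 to the future C-4 without creating a stereocentre.

Step 3
Reactants: 4 dimethyl 2-(pent-4-en-1-yl)malonate
Product: 6 dimethyl 2-(4-oxobutyl)malonate, via secondary ozonide 5 (not isolated)
Conditions: O3, CH2Cl2, −78 °C; then Me2S, −78 °C to rt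
Reagents that add atoms: ozone, [O-][O+]=O
Why: Ozonolysis with reductive work-up cleaves the only alkene to the aldehyde that becomes C-10 and creates no stereocentre.

Step 4
Reactants: 7 propiolic acid
Product: 8 (E)-3-iodoacrylic acid
Conditions: aq. HI (57 %), CuI (cat.), 130 °C
Reagents that add atoms: hydrogen iodide, I
Why: Hydroiodination of the alkynoic acid under equilibrating conditions gives the thermodynamically preferred E iodoalkene.

Step 5
Reactants: 8 (E)-3-iodoacrylic acid
Product: 9 methyl (E)-3-iodoacrylate
Conditions: MeOH, H2SO4 (cat.), reflux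
Reagents that add atoms: methanol, CO
Why: Fischer esterification leaves the alkenyl iodide and its E geometry untouched.

Step 6
Reactants: 10 cyclohexane-1,3-dione
Product: 11 3-ethoxycyclohex-2-en-1-one
Conditions: EtOH, p-toluenesulfonic acid (cat.), toluene, reflux (Dean–Stark)
Reagents that add atoms: ethanol, CCO
Why: Acid-catalysed enol ether formation with azeotropic removal of water gives the vinylogous ester needed for Stork–Danheiser chemistry.

Step 7
Reactants: 11 3-ethoxycyclohex-2-en-1-one
Product: 13 6-bromo-3-ethoxycyclohex-2-en-1-one, via lithium dienolate 12 (not isolated)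
Conditions: LiN(iPr)2, THF, −78 °C; then N-bromosuccinimide, −78 °C; H2O
Reagents that add atoms: N-bromosuccinimide, O=C1CCC(=O)N1Br
Why: Kinetic α′-deprotonation of the vinylogous ester followed by electrophilic bromination gives the racemic α′-bromo ketone, whose stereocentre is erased again in step 11.

Step 8
Reactants: 14 3-bromoprop-1-yne
Product: 16 tributyl(propa-1,2-dien-1-yl)stannane, via allenylmagnesium bromide 15 (not isolated)
Conditions: Mg, HgCl2 (cat.), Et2O, 0 °C; then Bu3SnCl, 0 °C to rt
Reagents that add atoms: tributyltin chloride, CCCC[Sn](Cl)(CCCC)CCCC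
Why: Grignard formation from propargyl bromide gives the allenyl magnesium species, which is transmetallated to the allenylstannane that later delivers C-15 to C-17.

Step 9
Reactants: 6 dimethyl 2-(4-oxobutyl)malonate; 9 methyl (E)-3-iodoacrylate
Product: 17 dimethyl 2-[(5E)-4-hydroxy-7-methoxy-7-oxohept-5-en-1-yl]malonate
Conditions: CrCl2 (3 equiv), NiCl2 (cat.), DMF, 25 °C; H2O
Reagents that add atoms: none
Why: The Nozaki–Hiyama–Kishi coupling adds the alkenyl iodide chemoselectively to the aldehyde with retention of the E geometry and tolerates the esters and the malonate C–H; the racemic carbinol centre is oxidised away in the next step.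

Step 10
Reactants: 17 dimethyl 2-[(5E)-4-hydroxy-7-methoxy-7-oxohept-5-en-1-yl]malonate
Product: 19 dimethyl (2R)-2-(2-methoxy-2-oxoethyl)-3-oxocyclohexane-1,1-dicarboxylate, via enone ester 18 (not isolated)
Conditions: MnO2, CH2Cl2, 25 °C, filter; then the 9-epi-quinidine- or 9-epi-quinine-type 1-[3,5-bis(trifluoromethyl)phenyl]-3-(6′-methoxycinchonan-9-yl)thiourea (10 mol %, one pseudoenantiomer), toluene, −20 °C
Reagents that add atoms: none
Why: Allylic oxidation to the 4-oxo-enoate is followed by a bifunctional-thiourea-catalysed intramolecular 6-exo-trig Michael addition of the malonate to the enoate β-carbon, which closes ring A and sets C-5 by catalyst-controlled facial attack. Whichever pseudoenantiomeric thiourea delivers the (2R) product is used.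

Step 11
Reactants: 19 dimethyl (2R)-2-(2-methoxy-2-oxoethyl)-3-oxocyclohexane-1,1-dicarboxylate; 13 6-bromo-3-ethoxycyclohex-2-en-1-one
Product: 21 methyl 5-(4-ethoxy-2-oxocyclohex-3-en-1-yl)-8-(2-methoxy-2-oxoethyl)-7-oxo-6-oxabicyclo[3.2.1]octane-1-carboxylate (19,10-lactone; 5β-H; 9β-H), via aldol adduct 20 (not isolated)
Conditions: Zn, Et2AlCl, CuBr (cat.), THF, −20 to 25 °C; H2O
Reagents that add atoms: none
Why: In this Reformatsky-type aldol addition the weakly basic aluminium enolate attacks the C-10 ketone equatorially, trans to the C-5 side chain and away from the axial C-4 ester. The closed Zimmerman–Traxler transition state of the cyclic E enolate, with the branched C-5 side equatorial, gives the anti C-9/C-10 relationship. The axial alkoxide then lactonises onto the 1,3-diaxial ester, which fixes C-4 and makes the addition irreversible.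

Step 12
Reactants: 21 the 19,10-lactone vinylogous ester
Product: 23 ring A/ring B/ring C enone lactone diester (13-oxo; C-8=C-14 double bond), via cyclised hydroxy enol ether 22 (not isolated)
Conditions: LiN(iPr)2 (1.1 equiv), THF, −78 to −40 °C; then 1 M aq. HCl, THF, 25 °C
Reagents that add atoms: water, O
Why: In this intramolecular Stork–Danheiser sequence the secondary ester CH2 (C-6) is deprotonated kinetically in preference to the tertiary C-9 hydrogen, which is shielded by the quaternary C-10 and is only as acidic as an ester α-hydrogen because its carbonyl is a vinylogous ester. The enolate adds 5-exo-trig to the vinylogous ester carbonyl at C-8, and acid hydrolysis with dehydration transposes the system to the enone. Ring B thus closes trans to ring A on the already fixed C-5 and C-10, while C-6 stays an epimerisable mixture.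

Step 13
Reactants: 23 the enone lactone diester; 16 tributyl(propa-1,2-dien-1-yl)stannane
Product: 24 8β-(prop-2-yn-1-yl) C-13 ketone lactone diester
Conditions: TiCl4, CH2Cl2, −78 °C; H2O
Reagents that add atoms: none
Why: In this TiCl4-promoted conjugate propargylation (Sakurai type) the allenylstannane reacts through its terminal carbon with allylic transposition. It attacks C-8 axially on the face anti to the C-10 substituent at C-9, which creates the quaternary centre with the propargyl group syn to H-9 (cis ring B/ring C fusion).

Step 14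
Reactants: 24 the 8β-propargyl C-13 ketone
Product: 25 7,18-dimethyl ester of the target gibberellin (C-6 epimer mixture)
Conditions: SmI2, HMPA, t-BuOH, THF, 0 °C
Reagents that add atoms: none
Why: The SmI2-generated C-13 ketyl radical cyclises 5-exo-dig onto the alkyne and the vinyl radical is reduced and protonated, which forms ring D with the tertiary 13-hydroxyl and the exocyclic methylene in the only configuration the one-carbon tether allows.

Step 15
Reactants: 25 7,18-dimethyl ester of the target gibberellin
Product: 27 the target gibberellin (10α,13-dihydroxy-20-norgibberell-16-ene-7,18,19-trioic acid 19,10-lactone), via tripotassium seco-salt 26 (not isolated)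
Conditions: KOH, MeOH, 25 °C (C-6 equilibration); then H2O added, reflux; then 2 M aq. HCl, 0 °C (pH 2)
Reagents that add atoms: potassium hydroxide, [K+].[OH-]
Why: In methanolic base the hindered C-6 ester first equilibrates through its enolate to the thermodynamically preferred 6β epimer (trans to C-4). Saponification then cleaves both methyl esters and the lactone. Cold acidification relactonises the 10α-hydroxyl with the only C-4 carboxyl that can reach it, which restores the 19,10-lactone without disturbing the acid-sensitive 13-hydroxy-16-ene.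

## Compound list

1 | malonic acid | OC(=O)CC(=O)O | starting material
2 | dimethyl malonate | COC(=O)CC(=O)OC | intermediate
3 | 5-bromopent-1-ene | C=CCCCBr | starting material
4 | dimethyl 2-(pent-4-en-1-yl)malonate | C=CCCCC(C(=O)OC)C(=O)OC | intermediate
5 | dimethyl 2-[3-(1,2,4-trioxolan-3-yl)propyl]malonate (secondary ozonide) | COC(=O)C(CCCC1OCOO1)C(=O)OC | intermediate
6 | dimethyl 2-(4-oxobutyl)malonate | O=CCCCC(C(=O)OC)C(=O)OC | intermediate
7 | propiolic acid | C#CC(=O)O | starting material
8 | (E)-3-iodoacrylic acid | OC(=O)/C=C/I | intermediate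
9 | methyl (E)-3-iodoacrylate | COC(=O)/C=C/I | intermediate
10 | cyclohexane-1,3-dione | O=C1CCCC(=O)C1 | starting material
11 | 3-ethoxycyclohex-2-en-1-one | CCOC1=CC(=O)CCC1 | intermediate
12 | lithium 5-ethoxycyclohexa-1,5-dien-1-olate | [Li+].CCOC1=CC([O-])=CCC1 | intermediate
13 | 6-bromo-3-ethoxycyclohex-2-en-1-one (racemic) | CCOC1=CC(=O)C(Br)CC1 | intermediate
14 | 3-bromoprop-1-yne | C#CCBr | starting material
15 | propa-1,2-dien-1-ylmagnesium bromide | C=C=C[Mg]Br | intermediate
16 | tributyl(propa-1,2-dien-1-yl)stannane | CCCC[Sn](CCCC)(CCCC)C=C=C | intermediate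
17 | dimethyl 2-[(5E)-4-hydroxy-7-methoxy-7-oxohept-5-en-1-yl]malonate (racemic carbinol) | COC(=O)/C=C/C(O)CCCC(C(=O)OC)C(=O)OC | intermediate
18 | dimethyl 2-[(5E)-7-methoxy-4,7-dioxohept-5-en-1-yl]malonate | COC(=O)/C=C/C(=O)CCCC(C(=O)OC)C(=O)OC | intermediate
19 | dimethyl (2R)-2-(2-methoxy-2-oxoethyl)-3-oxocyclohexane-1,1-dicarboxylate (ring A fragment, C-5 set) | COC(=O)C[C@H]1C(=O)CCCC1(C(=O)OC)C(=O)OC | intermediate
20 | dimethyl 3-(4-ethoxy-2-oxocyclohex-3-en-1-yl)-3-hydroxy-2-(2-methoxy-2-oxoethyl)cyclohexane-1,1-dicarboxylate (5β-H, 9β-H, 10α-OH) | CCOC1=CC(=O)[C@@H](CC1)[C@]1(O)CCCC(C(=O)OC)(C(=O)OC)[C@H]1CC(=O)OC | intermediate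
21 | methyl 5-(4-ethoxy-2-oxocyclohex-3-en-1-yl)-8-(2-methoxy-2-oxoethyl)-7-oxo-6-oxabicyclo[3.2.1]octane-1-carboxylate (19,10-lactone; 5β-H, 9β-H) | CCOC1=CC(=O)[C@@H](CC1)[C@@]12CCC[C@@](C(=O)OC)(C(=O)O1)[C@H]2CC(=O)OC | intermediate
22 | ring B-closed 8-hydroxy 13-ethoxy-13-ene lactone diester (C-6 and C-8 epimer mixture) | CCOC=1CC[C@H]2[C@@]34CCC[C@@](C(=O)OC)(C(=O)O3)[C@H]4C(C(=O)OC)C2(O)C=1 | intermediate
23 | ring A/ring B/ring C enone lactone diester (13-oxo, C-8=C-14; 5β-H, 9β-H; C-6 epimer mixture) | O=C1CC[C@H]2[C@@]34CCC[C@@](C(=O)OC)(C(=O)O3)[C@H]4C(C(=O)OC)C2=C1 | intermediate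
24 | 8β-(prop-2-yn-1-yl) 13-ketone lactone diester (C-6 epimer mixture) | C#CC[C@]23CC(=O)CC[C@H]2[C@@]12CCC[C@@](C(=O)OC)(C(=O)O1)[C@H]2C3C(=O)OC | intermediate
25 | 7,18-dimethyl ester of the target gibberellin (C-6 epimer mixture) | C=C1C[C@]23C[C@@]1(O)CC[C@H]2[C@@]12CCC[C@@](C(=O)OC)(C(=O)O1)[C@H]2C3C(=O)OC | intermediate
26 | tripotassium salt of the lactone-opened 10α,13-dihydroxy 7,18,19-tricarboxylate (6β) | C=C1C[C@]23C[C@@]1(O)CC[C@H]2[C@]1(O)CCCC(C(=O)[O-])(C(=O)[O-])[C@H]1[C@@H]3C(=O)[O-].[K+].[K+].[K+] | intermediate
27 | target gibberellin: 10α,13-dihydroxy-20-norgibberell-16-ene-7,18,19-trioic acid 19,10-lactone (6β-carboxyl) | C=C1C[C@]23C[C@@]1(O)CC[C@H]2[C@@]12CCC[C@@](C(=O)O)(C(=O)O1)[C@H]2[C@@H]3C(=O)O | target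

## Step count and risks

Total step count: 15.
Longest linear sequence: 10 steps (1, 2, 3, 9, 10, 11, 12, 13, 14, 15).

Steps most likely to fail:

**Step 11** (union of 19 and 13). The ketone is hindered and enolisable, and the C-9/C-10 diastereoselectivity rests on a closed transition state. The fallback sets out from 11 and 19 and comes back at 21. The kinetic enolate of 11 (LiN(iPr)2, THF, −78 °C) is trapped with tert-butyldimethylsilyl chloride to give tert-butyl[(5-ethoxycyclohexa-1,5-dien-1-yl)oxy]dimethylsilane F1. This cross-conjugated silyl dienol ether is added to ketone 19 in a TiCl4-mediated Mukaiyama aldol reaction (CH2Cl2, −78 °C). The titanium aldolate corresponds to 20 and lactonises on warming to 21.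

**Step 12** (ring B closure). Deprotonation at C-9 instead of C-6 would expel the lactone carboxylate by β-elimination. The fallback sets out from 20 and comes back at 23. The aluminium aldolate of step 11 is quenched at −78 °C with triethylsilyl trifluoromethanesulfonate and 2,6-lutidine, before it lactonises, to give the 10α-triethylsilyloxy triester F2, in which the C-10 oxygen is a poor leaving group. Treatment with LiN(iPr)2 closes ring B to the 8-hydroxy enol ether F3. Aqueous HCl followed by p-toluenesulfonic acid in toluene at 60 °C removes the silyl group, transposes the enol ether to the enone and closes the 19,10-lactone, giving 23.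

**Step 13** (conjugate propargylation at the hindered C-8). The fallback sets out from 23 and comes back at 24. A Sakurai allylation (allyltrimethylsilane, TiCl4, CH2Cl2, −78 °C) gives the 8β-allyl 13-ketone F4 with the same facial selectivity. Ozonolysis (O3, then Me2S) gives the 8β-(2-oxoethyl) 13-ketone F5. Seyferth–Gilbert homologation with dimethyl (1-diazo-2-oxopropyl)phosphonate and K2CO3 in MeOH converts the aldehyde into the terminal alkyne of 24.

Further compounds
F1 | step 11 | tert-butyl[(5-ethoxycyclohexa-1,5-dien-1-yl)oxy]dimethylsilane | CCOC1=CC(O[Si](C)(C)C(C)(C)C)=CCC1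
F2 | step 12 | dimethyl 3-(4-ethoxy-2-oxocyclohex-3-en-1-yl)-2-(2-methoxy-2-oxoethyl)-3-(triethylsilyloxy)cyclohexane-1,1-dicarboxylate (5β-H, 9β-H, 10α-O) | CCOC1=CC(=O)[C@@H](CC1)[C@]1(O[Si](CC)(CC)CC)CCCC(C(=O)OC)(C(=O)OC)[C@H]1CC(=O)OC
F3 | step 12 | ring B-closed 8-hydroxy 13-ethoxy-13-ene 10α-triethylsilyloxy triester (C-6 and C-8 epimer mixture) | CCOC=1CC[C@H]2[C@]3(O[Si](CC)(CC)CC)CCCC(C(=O)OC)(C(=O)OC)[C@H]3C(C(=O)OC)C2(O)C=1
F4 | step 13 | 8β-(prop-2-en-1-yl) 13-ketone lactone diester (C-6 epimer mixture) | C=CC[C@]23CC(=O)CC[C@H]2[C@@]12CCC[C@@](C(=O)OC)(C(=O)O1)[C@H]2C3C(=O)OC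
F5 | step 13 | 8β-(2-oxoethyl) 13-ketone lactone diester (C-6 epimer mixture) | O=CC[C@]23CC(=O)CC[C@H]2[C@@]12CCC[C@@](C(=O)OC)(C(=O)O1)[C@H]2C3C(=O)OC
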